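The ring (numbered from the ester-bearing alkene carbon C1) is cut into a four-carbon phosphonate aldehyde (C1, C6, C5, C4) and a two-carbon acyloxy enolsilane (C3, C2). The key step exploits the contiguous oxygenated carbons C3–C4–C5 and the ring enoate C1=C2. A chelation-controlled Mukaiyama aldol joins C3 to C4, generating the free C4 hydroxyl from an aldehyde. In the same flask a magnesium/amine-mediated intramolecular Horner–Wadsworth–Emmons reaction joins C1 to C2 and closes the cyclohexene. The precursor is an open-chain α-alkoxy aldehyde with a phosphonoacetate terminus, made by organocatalytic Michael addition. The C3 ester arrives with the enolsilane; the chelating C5 PMB ether is exchanged for the second ester afterwards.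

Key step: step 5

Assumption: (2E)-3-methylpent-2-enoic acid (1), 2-[(4-methoxybenzyl)oxy]acetaldehyde (6) and trimethyl 2-phosphonoacrylate (7) are taken as catalogue compounds; the phosphorus-bearing carbon of 8 and 9 is an inconsequential epimer mixture because it becomes sp2 in step 5.

Step 1
Reactants: 1 (2E)-3-methylpent-2-enoic acid; 2 2,2-dimethoxyethanol
Product: 3 2,2-dimethoxyethyl (2E)-3-methylpent-2-enoate
Conditions: DCC, DMAP (cat.), CH2Cl2, 0 °C → rt
Reagents that add atoms: none
Why: Steglich esterification of a primary alcohol; carbodiimide activation with catalytic DMAP should leave the E-trisubstituted enoate untouched.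

Step 2
Reactants: 3 2,2-dimethoxyethyl (2E)-3-methylpent-2-enoate
Product: 4 2-oxoethyl (2E)-3-methylpent-2-enoate
Conditions: TFA/H2O, CH2Cl2, 0 °C → rt; azeotropic drying, used fresh
Reagents that add atoms: water, O
Why: acid-catalysed acetal hydrolysis should unmask the aldehyde without cleaving the conjugated ester.

Step 3
Reactants: 4 2-oxoethyl (2E)-3-methylpent-2-enoate
Product: 5 (Z)-2-[(trimethylsilyl)oxy]ethenyl (2E)-3-methylpent-2-enoate
Conditions: TMSCl, Et3N, MeCN, rt; pentane extraction, non-aqueous work-up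
Reagents that add atoms: chlorotrimethylsilane, C[Si](C)(C)Cl
Why: soft enolisation and O-silylation of an α-acyloxy aldehyde (silyl enol ether formation), expected to give the Z enol ether as for acetoxyacetaldehyde.

Step 4
Reactants: 6 2-[(4-methoxybenzyl)oxy]acetaldehyde; 7 methyl 2-(dimethoxyphosphoryl)prop-2-enoate
Product: 8 methyl (4R)-2-(dimethoxyphosphoryl)-4-[(4-methoxybenzyl)oxy]-5-oxopentanoate (epimer mixture at C2)
Conditions: (S)-α,α-diphenylprolinol TMS ether (10 mol%), ClCH2CO2H (20 mol%), CH2Cl2, 0 °C; short silica plug, used directly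
Reagents that add atoms: none
Why: enamine-catalysed asymmetric Michael addition (Hayashi–Jørgensen catalyst) of an α-alkoxy aldehyde to a geminally activated vinylphosphonate; attack on the anti-(E)-enamine face remote from the CPh2OTMS group should set the alkoxy carbon as R, while the P-bearing carbon forms unselectively and is destroyed later.

Step 5
Reactants: 8 methyl (4R)-2-(dimethoxyphosphoryl)-4-[(4-methoxybenzyl)oxy]-5-oxopentanoate; 5 (Z)-2-[(trimethylsilyl)oxy]ethenyl (2E)-3-methylpent-2-enoate
Product: 10 methyl (3R,4S,5R)-4-hydroxy-5-[(4-methoxybenzyl)oxy]-3-{[(2E)-3-methylpent-2-enoyl]oxy}cyclohex-1-ene-1-carboxylate, via open-chain aldol adduct 9 (not isolated)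
Conditions: 5 (1.5 equiv), MgBr2·OEt2 (3 equiv), CH2Cl2, −20 → 0 °C; then Et3N (5 equiv), THF, 0 °C → rt; aq. citric acid
Reagents that add atoms: none
Why: MgBr2 binds the aldehyde oxygen and the α-OPMB oxygen of 8 in a five-membered chelate, the (Z)-acyloxy enolsilane 5 adds through an open transition state (Mukaiyama aldol) to give the magnesium aldolate of 9, and Et3N then deprotonates the magnesium-bound phosphonoacetate, whose carbanion attacks the newly formed C2 aldehyde and eliminates dimethyl phosphate (intramolecular Horner–Wadsworth–Emmons). The closest known reactions are the MgBr2-mediated Mukaiyama aldol of 2-acyloxy enolsilanes with α-oxy aldehydes used for hexose assembly, the MgBr2/Et3N (Rathke) HWE olefination, and tandem aldol/intramolecular HWE cyclitol syntheses. The six-membered ring closes by 6-exo-trig addition of the C1 carbanion to the C2 carbonyl followed by syn-elimination of the oxaphosphetane, which can only give the endocyclic C1=C2 bond. C4 (S) is set by Cram-chelate control from the C5 stereocentre (attack anti to the C6 chain, 4,5-syn, trans on the ring) and C3 (R) by the anti simple diastereoselection expected for Z-acyloxy enolsilanes in CH2Cl2 (3,4-anti, cis on the ring); C5 is carried through and both C1 epimers of 8 converge. The step needs anti-Felkin facial selectivity, secured by the chelating PMB ether and the bidentate Lewis acid, and chemoselective olefination, secured because excess 5 stays masked as an enolsilane so that the only aldehyde present when base is added is the one placed six atoms from the carbanion.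

Step 6
Reactants: 10 methyl (3R,4S,5R)-4-hydroxy-5-[(4-methoxybenzyl)oxy]-3-{[(2E)-3-methylpent-2-enoyl]oxy}cyclohex-1-ene-1-carboxylate
Product: 11 methyl (3R,4S,5R)-5-[(4-methoxybenzyl)oxy]-3-{[(2E)-3-methylpent-2-enoyl]oxy}-4-[(triethylsilyl)oxy]cyclohex-1-ene-1-carboxylate
Conditions: TESOTf, 2,6-lutidine, CH2Cl2, −78 → 0 °C
Reagents that add atoms: triethylsilyl trifluoromethanesulfonate, CC[Si](CC)(CC)OS(=O)(=O)C(F)(F)F
Why: silylation of the hindered secondary alcohol with a silyl triflate and a non-nucleophilic base should mask O4 without disturbing esters or stereocentres.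

Step 7
Reactants: 11 methyl (3R,4S,5R)-5-[(4-methoxybenzyl)oxy]-3-{[(2E)-3-methylpent-2-enoyl]oxy}-4-[(triethylsilyl)oxy]cyclohex-1-ene-1-carboxylate
Product: 12 methyl (3R,4S,5R)-5-hydroxy-3-{[(2E)-3-methylpent-2-enoyl]oxy}-4-[(triethylsilyl)oxy]cyclohex-1-ene-1-carboxylate
Conditions: DDQ, CH2Cl2/pH 7 phosphate buffer (10:1), 0 °C → rt
Reagents that add atoms: none
Why: oxidative cleavage of the PMB ether by DDQ (benzylic oxidation, then hydrolysis) should be orthogonal to the TES ether and the esters under buffered conditions.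

Step 8
Reactants: 12 methyl (3R,4S,5R)-5-hydroxy-3-{[(2E)-3-methylpent-2-enoyl]oxy}-4-[(triethylsilyl)oxy]cyclohex-1-ene-1-carboxylate; 1 (2E)-3-methylpent-2-enoic acid
Product: 13 methyl (3R,4S,5R)-3,5-bis{[(2E)-3-methylpent-2-enoyl]oxy}-4-[(triethylsilyl)oxy]cyclohex-1-ene-1-carboxylate
Conditions: 1 (2 equiv), DCC, DMAP (cat.), CH2Cl2, 0 °C → rt
Reagents that add atoms: none
Why: Steglich esterification at oxygen retains the C5 configuration, and with O4 blocked no regiochemical question arises.

Step 9
Reactants: 13 methyl (3R,4S,5R)-3,5-bis{[(2E)-3-methylpent-2-enoyl]oxy}-4-[(triethylsilyl)oxy]cyclohex-1-ene-1-carboxylate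
Product: 14 methyl (3R,4S,5R)-4-hydroxy-3,5-bis{[(2E)-3-methylpent-2-enoyl]oxy}cyclohex-1-ene-1-carboxylate (CNP0268575.1)
Conditions: HF·pyridine, pyridine, THF, 0 °C
Reagents that add atoms: none
Why: fluoride-mediated Si–O cleavage in a mildly acidic buffered medium should release the O4 hydroxyl while suppressing base-catalysed acyl migration.

Compound list
1 | (2E)-3-methylpent-2-enoic acid | CC/C(C)=C/C(=O)O | starting material
2 | 2,2-dimethoxyethanol | OCC(OC)OC | starting material
3 | 2,2-dimethoxyethyl (2E)-3-methylpent-2-enoate | CC/C(C)=C/C(=O)OCC(OC)OC | intermediate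
4 | 2-oxoethyl (2E)-3-methylpent-2-enoate | CC/C(C)=C/C(=O)OCC=O | intermediate
5 | (Z)-2-[(trimethylsilyl)oxy]ethenyl (2E)-3-methylpent-2-enoate | CC/C(C)=C/C(=O)O/C=C\O[Si](C)(C)C | intermediate
6 | 2-[(4-methoxybenzyl)oxy]acetaldehyde | COc1ccc(COCC=O)cc1 | starting material
7 | methyl 2-(dimethoxyphosphoryl)prop-2-enoate (trimethyl 2-phosphonoacrylate) | C=C(C(=O)OC)P(=O)(OC)OC | starting material
8 | methyl (4R)-2-(dimethoxyphosphoryl)-4-[(4-methoxybenzyl)oxy]-5-oxopentanoate (C2 epimer mixture) | COC(=O)C(P(=O)(OC)OC)C[C@@H](OCc1ccc(OC)cc1)C=O | intermediate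
9 | methyl (4R,5S,6S)-2-(dimethoxyphosphoryl)-5-hydroxy-4-[(4-methoxybenzyl)oxy]-6-{[(2E)-3-methylpent-2-enoyl]oxy}-7-oxoheptanoate (formed as its magnesium aldolate, not isolated) | O=C[C@@H](OC(=O)/C=C(\C)CC)[C@@H](O)[C@H](OCc1ccc(OC)cc1)CC(C(=O)OC)P(=O)(OC)OC | intermediate
10 | methyl (3R,4S,5R)-4-hydroxy-5-[(4-methoxybenzyl)oxy]-3-{[(2E)-3-methylpent-2-enoyl]oxy}cyclohex-1-ene-1-carboxylate | CC/C(C)=C/C(=O)O[C@@H]1C=C(C(=O)OC)C[C@@H](OCc2ccc(OC)cc2)[C@@H]1O | intermediate
11 | methyl (3R,4S,5R)-5-[(4-methoxybenzyl)oxy]-3-{[(2E)-3-methylpent-2-enoyl]oxy}-4-[(triethylsilyl)oxy]cyclohex-1-ene-1-carboxylate | CC/C(C)=C/C(=O)O[C@@H]1C=C(C(=O)OC)C[C@@H](OCc2ccc(OC)cc2)[C@@H]1O[Si](CC)(CC)CC | intermediate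
12 | methyl (3R,4S,5R)-5-hydroxy-3-{[(2E)-3-methylpent-2-enoyl]oxy}-4-[(triethylsilyl)oxy]cyclohex-1-ene-1-carboxylate | CC/C(C)=C/C(=O)O[C@@H]1C=C(C(=O)OC)C[C@@H](O)[C@@H]1O[Si](CC)(CC)CC | intermediate
13 | methyl (3R,4S,5R)-3,5-bis{[(2E)-3-methylpent-2-enoyl]oxy}-4-[(triethylsilyl)oxy]cyclohex-1-ene-1-carboxylate | CC/C(C)=C/C(=O)O[C@@H]1C=C(C(=O)OC)C[C@@H](OC(=O)/C=C(\C)CC)[C@@H]1O[Si](CC)(CC)CC | intermediate
14 | methyl (3R,4S,5R)-4-hydroxy-3,5-bis{[(2E)-3-methylpent-2-enoyl]oxy}cyclohex-1-ene-1-carboxylate | CC/C(C)=C/C(=O)O[C@@H]1C=C(C(=O)OC)C[C@@H](OC(=O)/C=C(\C)CC)[C@@H]1O | target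

Total steps: 9. Longest linear sequence: 8 steps (1 → 3 → 4 → 5 → 10 → 11 → 12 → 13 → 14).

Steps most likely to fail

Step 5. Once the amine is added, the unprotected magnesium aldolate may undergo retro-aldol cleavage, β-elimination, epimerisation at C3 or an O3→O4 acyl shift faster than the ring closes; the anti simple diastereoselection of the aldol may also be incomplete. The fallback gives up the one-pot cascade for a protected, stepwise sequence that sets out from 8. The Mukaiyama aldol with 5 (MgBr2·OEt2, CH2Cl2, −20 °C) is run alone and the aldolate oxygen is capped in the same flask (TESOTf, 2,6-lutidine). This gives the isolable silyl-protected aldehyde methyl (4R,5S,6S)-2-(dimethoxyphosphoryl)-4-[(4-methoxybenzyl)oxy]-6-{[(2E)-3-methylpent-2-enoyl]oxy}-7-oxo-5-[(triethylsilyl)oxy]heptanoate F1, from which the diastereomers can be separated. The ring is then closed in a separate Masamune–Roush olefination (LiCl, iPr2NEt, MeCN, rt). The sequence returns to the route at 11, so step 6 is no longer needed.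

Step 4. Enamine formation from the α-alkoxy aldehyde may be slow or poorly face-selective, 6 may self-condense, 7 may oligomerise, and 8 may partly racemise through the catalyst. The fallback replaces catalysis by a stoichiometric chiral auxiliary and sets out from 6. Condensation with 1-amino-2-(methoxymethyl)pyrrolidine (SAMP or RAMP, its handedness selected for the (4R) adduct) gives the hydrazone 2-(methoxymethyl)-N-{(E)-2-[(4-methoxybenzyl)oxy]ethylidene}pyrrolidin-1-amine F2. Deprotonation with LDA (THF, −78 °C) and azaenolate Michael addition to 7 (Enders hydrazone method) should give methyl (4R)-2-(dimethoxyphosphoryl)-4-[(4-methoxybenzyl)oxy]-5-{[2-(methoxymethyl)pyrrolidin-1-yl]imino}pentanoate F3. Two-phase hydrolysis (saturated aqueous oxalic acid, Et2O) releases the aldehyde and returns to the route at 8.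

Step 2. The neighbouring acyloxy group destabilises the oxocarbenium ion, so acetal hydrolysis may be sluggish; forcing acid would start to cleave the ester, and the liberated aldehyde may be lost as hydrate or oligomers on concentration. The fallback reaches the aldehyde by oxidation under anhydrous conditions and sets out from 1. Mono-esterification of a large excess of ethylene glycol (DCC, DMAP, CH2Cl2) gives 2-hydroxyethyl (2E)-3-methylpent-2-enoate F4. Dess–Martin oxidation (CH2Cl2, NaHCO3, rt) then returns to the route at 4.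

Further compounds
F1 | step 5 | methyl (4R,5S,6S)-2-(dimethoxyphosphoryl)-4-[(4-methoxybenzyl)oxy]-6-{[(2E)-3-methylpent-2-enoyl]oxy}-7-oxo-5-[(triethylsilyl)oxy]heptanoate | O=C[C@@H](OC(=O)/C=C(\C)CC)[C@@H](O[Si](CC)(CC)CC)[C@H](OCc1ccc(OC)cc1)CC(C(=O)OC)P(=O)(OC)OC
F2 | step 4 | 2-(methoxymethyl)-N-{(E)-2-[(4-methoxybenzyl)oxy]ethylidene}pyrrolidin-1-amine (hand of the auxiliary not drawn here or in F3) | COCC1CCCN1/N=C/COCc1ccc(OC)cc1
F3 | step 4 | methyl (4R)-2-(dimethoxyphosphoryl)-4-[(4-methoxybenzyl)oxy]-5-{[2-(methoxymethyl)pyrrolidin-1-yl]imino}pentanoate | COCC1CCCN1/N=C/[C@H](OCc1ccc(OC)cc1)CC(C(=O)OC)P(=O)(OC)OC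
F4 | step 2 | 2-hydroxyethyl (2E)-3-methylpent-2-enoate | CC/C(C)=C/C(=O)OCCO
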